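**Plan**

1. Retrosynthetic cuts, in order: the C9 ester C–O bond; the lactone O8–C12 bond (C12 traced back to the isopropenyl methyl); the ether C5–O bond together with C5–H; the C4–C5 bond; the C10–C1 bond; C5 and C10 are then reconnected as the ring alkene of (S)-carvone.
2. Forward: the carvone ring (C5–C10) sets C7–C9 and is cleaved at C5=C10; a C1–C4 chain is added at C10; the ten-membered carbocycle closes at C4–C5; oxepane rings A and B close together; the γ-lactone and then the ester follow.
3. Enabling feature: C5 and C10 lie 1,6 across the carbocycle C1–C10, so a C10 hydroxyl and a C5 ketone meet as a bridged hemiketal whose oxygen completes ring A (O, C10, C1–C4, C5) and ring B (O, C5, C6–C9, C10).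
4. Stereochemistry: C7 from (S)-carvone; C8 by enolate hydroxylation trans to C7; C9 by Luche reduction trans to O8; C10 by Felkin–Anh Grignard addition beside C9–OTBS; C4 by equilibration; C5 dictated by the oxygen bridge; the acyl stereocentre from (R)-2-methylbutanoic acid.

Key step: step 12

Remark: atom labels C1–C15 follow the target (carbocycle C1–C10, C14 on C10, C15 on C4, C11–C13 the lactone carbons) and are kept for every intermediate; hydroxy ketone 17 is assumed to equilibrate freely with its bridged hemiketal 18.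

**Route**

Step 1
Reactants: 1 (S)-carvone
Product: 3 (5R,6R)-6-hydroxycarvone (hydroxyl on C8 trans to the C7 isopropenyl group), via lithium dienolate 2 (not isolated)
Conditions: LiN(iPr)2, THF, −78 °C; then (1S)-(+)-(10-camphorsulfonyl)oxaziridine, −78 to −40 °C; aq. NH4Cl
Reagents that add atoms: (1S)-(+)-(10-camphorsulfonyl)oxaziridine, CC1(C)C2CCC13CS(=O)(=O)N4OC34C2
Why: kinetic α′-deprotonation gives the cross-conjugated enolate, and its hydroxylation by the N-sulfonyloxaziridine (Davis-type enolate oxidation) should occur anti to the neighbouring isopropenyl group, which sets C8 trans to C7 in the diequatorial arrangement that is also the thermodynamic one.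

Step 2
Reactants: 3 (5R,6R)-6-hydroxycarvone
Product: 4 (1R,2R,6R)-3-methyl-6-(prop-1-en-2-yl)cyclohex-3-ene-1,2-diol (C8/C9 trans-diol)
Conditions: NaBH4, CeCl3·7H2O, MeOH, −78 °C
Reagents that add atoms: none
Why: Luche 1,2-reduction of the enone; axial hydride attack on the half-chair and delivery from the C8 alkoxyborohydride both place the new hydrogen cis to O8, so the C9 hydroxyl should end equatorial, trans to O8 and cis to the isopropenyl group as in the reduction of carvone to cis-carveol.

Step 3
Reactants: 4 trans-diol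
Product: 5 epoxy diol (C5–C10 epoxide cis to the C9 hydroxyl)
Conditions: VO(acac)2 (cat.), t-BuOOH, CH2Cl2, 0 °C
Reagents that add atoms: tert-butyl hydroperoxide, CC(C)(C)OO
Why: hydroxyl-directed vanadium-catalysed epoxidation touches only the ring alkene allylic to the C9 hydroxyl and leaves the isopropenyl group alone; the epoxide configuration (syn to C9–OH) is of no consequence because both carbons become carbonyl groups.

Step 4
Reactants: 5 epoxy diol
Product: 6 bis-TBS ether of 5
Conditions: TBSOTf, 2,6-lutidine, CH2Cl2, −78 °C, cold quench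
Reagents that add atoms: tert-butyldimethylsilyl trifluoromethanesulfonate, CC(C)(C)[Si](C)(C)OS(=O)(=O)C(F)(F)F
Why: silyl triflate silylation of both hindered secondary hydroxyls; the buffered medium and low temperature should keep the neighbouring epoxide from silyl-triflate-promoted opening.

Step 5
Reactants: 6 bis-TBS epoxide
Product: 8 (3R,4R,5S)-4,5-bis(TBSO)-6-oxo-3-(prop-1-en-2-yl)heptanal (C5 aldehyde and C10 methyl ketone), via vicinal diol 7 (not isolated)
Conditions: H5IO6, THF–H2O, 0 °C to rt
Reagents that add atoms: water, O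
Why: periodic acid hydrolyses the trisubstituted epoxide and cleaves the resulting glycol (Malaprade cleavage) between C5 and C10; the silyl ether on O9 stops cleavage from running on towards C9, and C7–C9 are not touched.

Step 6
Reactants: 8 keto-aldehyde
Product: 9 keto-acetal (C5 dimethyl acetal of 8)
Conditions: HC(OMe)3, pyridinium p-toluenesulfonate (cat.), MeOH, rt
Reagents that add atoms: trimethyl orthoformate, COC(OC)OC
Why: acid-catalysed acetalisation is chemoselective for the aldehyde, since the hindered α-silyloxy methyl ketone does not ketalise under these conditions and secondary TBS ethers survive.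

Step 7
Reactants: 9 keto-acetal, 10 2-(3-chloropropyl)-2-methyl-1,3-dioxolane
Product: 12 (10R) tertiary alcohol carrying the ketal-masked C1–C4/C15 chain, via Grignard reagent 11 (not isolated)
Conditions: 10, Mg, THF, reflux; then 9, THF, −78 to −40 °C; aq. NH4Cl
Reagents that add atoms: none
Why: Grignard addition to the methyl ketone under Felkin–Anh control: the non-chelating C9–OTBS bond stands perpendicular to the carbonyl and the nucleophile enters anti to it past H9, which should make O9 and the new C10 hydroxyl erythro (10R), any minor C10 epimer being removed here.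

Step 8
Reactants: 12 tertiary alcohol
Product: 13 seco hydroxy keto-aldehyde (C5 aldehyde, C4 methyl ketone, C10 tertiary alcohol)
Conditions: TsOH·H2O (cat.), acetone–H2O, rt
Reagents that add atoms: water, O
Why: acid-catalysed hydrolysis releases the aldehyde from its dimethyl acetal and the ketone from its dioxolane in one operation, conditions that hindered secondary TBS ethers tolerate.

Step 9
Reactants: 13 seco hydroxy keto-aldehyde
Product: 14 ten-membered 4,5,10-triol (C4/C5 diastereomer mixture)
Conditions: TiCl3(DME)1.5, Zn–Cu couple, DME, 25 °C, syringe-pump addition; aq. K2CO3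
Reagents that add atoms: none
Why: low-valent titanium couples the C5 aldehyde with the C4 ketone under high dilution (McMurry-type intramolecular pinacol coupling), a reaction type established for ten-membered carbocycles; the two new carbinol configurations do not matter because C5 is oxidised and C4 deoxygenated next.

Step 10
Reactants: 14 triol
Product: 15 4,10-dihydroxy-5-ketone (α-hydroxy ketone)
Conditions: SO3·pyridine, DMSO, iPr2NEt, CH2Cl2, 0 °C
Reagents that add atoms: none
Why: Parikh–Doering oxidation converts the only secondary alcohol (C5) to the ketone without glycol cleavage; both tertiary alcohols are inert.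

Step 11
Reactants: 15 α-hydroxy ketone
Product: 17 (4S,7R,8R,9S,10R)-8,9-bis(TBSO)-10-hydroxygermacr-11(13)-en-5-one, via C4-epimeric ketone mixture 16 (not isolated)
Conditions: SmI2, THF–MeOH, −78 °C; then DBU, CH2Cl2, rt
Reagents that add atoms: none
Why: samarium diiodide cleaves the C4–O bond α to the ketone (reduction of an α-hydroxy ketone through the ketyl and samarium enolate), and DBU then equilibrates C4 through the open-chain enol toward the epimer expected to be favoured, with the methyl group syn to the oxygen bridge and anti to C6 in the bridged hemiketal form (4S).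

Step 12
Reactants: 17 hydroxy ketone
Product: 20 (4S,5R,7R,8R,9S,10R)-8,9-bis(TBSO)-5,10-epoxygermacr-11(13)-ene, via bridged hemiketal 18 (not isolated), via oxocarbenium ion 19 (not isolated)
Conditions: Et3SiH, TMSOTf, CH2Cl2, −78 to −40 °C; Et3N then aq. NaHCO3
Reagents that add atoms: none
Why: The C10 hydroxyl adds across the ring to the C5 ketone to give bridged hemiketal 18; TMSOTf removes its hydroxyl to give the bridgehead oxocarbenium ion 19, which Et3SiH reduces, the closest known reaction type being the Et3SiH/TMSOTf reductive etherification of hydroxy ketones and bridged hemiketals. Ring A (through C1–C4) and ring B (through C6–C9) are each closed by a transannular 7-exo-trig attack of the C10 oxygen on the C5 carbonyl, both in the same event. C5 is the only new stereocentre and is controlled by C10: the oxygen must span C5 and C10 on one face, so hydride can only enter at the exo lobe and H5 should end opposite the bridge (5R). The selectivity needed is hydride capture ahead of proton loss from C4 (enol ether, epimerisation) and ahead of alkene attack on the cation. Low temperature and excess silane should secure the first, and the C7 isopropenyl group lies on the oxygen-bridge face, away from the exo lobe, which should secure the second. The TBS ethers keep O8 and O9 from competing as nucleophiles for C5.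

Step 13
Reactants: 20 bridged ether
Product: 22 germacr-11(13)-en-12-al (2-substituted acrolein at C7), via allylic alcohol 21 (not isolated)
Conditions: SeO2 (cat.), t-BuOOH, CH2Cl2, rt; then Dess–Martin periodinane, NaHCO3, CH2Cl2
Reagents that add atoms: selenium dioxide, O=[Se]=O; tert-butyl hydroperoxide, CC(C)(C)OO
Why: Riley-type allylic oxidation (ene reaction then [2,3]-shift) should take the isopropenyl methyl group, the only allylic CH3 in the molecule, and the periodinane carries the allylic alcohol on to the enal.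

Step 14
Reactants: 22 enal
Product: 23 germacr-11(13)-en-12-oic acid (acrylic acid at C7)
Conditions: NaClO2, NaH2PO4, 2-methyl-2-butene, t-BuOH–H2O, rt
Reagents that add atoms: sodium chlorite, [Na+].[O-]Cl=O
Why: Pinnick oxidation converts the enal to the acrylic acid without touching the alkene, the ether bridge or the silyl ethers.

Step 15
Reactants: 23 acrylic acid
Product: 25 9-hydroxy-5,10-epoxygermacr-11(13)-en-12,8-olide, via dihydroxy acid 24 (not isolated)
Conditions: 48% aq. HF, MeCN, rt
Reagents that add atoms: none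
Why: fluoride-mediated desilylation frees O8 and O9, and acid-catalysed lactonisation should take O8 in a 5-exo-trig closure to the trans-fused γ-lactone, because the alternative δ-lactone on O9 would be a strained bridged ring.

Step 16
Reactants: 25 hydroxy lactone, 26 (R)-2-methylbutanoic acid
Product: 27 target, the 9-O-[(R)-2-methylbutanoyl] ester of 25
Conditions: DCC, DMAP (cat.), CH2Cl2, 0 °C to rt
Reagents that add atoms: none
Why: Steglich esterification acylates the remaining C9 hydroxyl; the acyl stereocentre comes unchanged from the acid, and the low temperature limits α-epimerisation of the activated acid.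

**Compound list**

1 | (S)-carvone, (5S)-2-methyl-5-(prop-1-en-2-yl)cyclohex-2-en-1-one | CC1=CC[C@@H](CC1=O)C(C)=C | starting material
2 | lithium dienolate of 1 (O–C9=C8, not isolated) | CC1=CC[C@@H](C=C1[O-])C(C)=C.[Li+] | intermediate
3 | (5R,6R)-6-hydroxy-2-methyl-5-(prop-1-en-2-yl)cyclohex-2-en-1-one | CC1=CC[C@H](C(C)=C)[C@@H](O)C1=O | intermediate
4 | (1R,2R,6R)-3-methyl-6-(prop-1-en-2-yl)cyclohex-3-ene-1,2-diol | CC1=CC[C@H](C(C)=C)[C@@H](O)[C@@H]1O | intermediate
5 | 1-methyl-4-(prop-1-en-2-yl)-7-oxabicyclo[4.1.0]heptane-2,3-diol, epoxide cis to the adjacent (C9) hydroxyl, diol trans | C[C@@]12O[C@@H]1C[C@H](C(C)=C)[C@@H](O)[C@@H]2O | intermediate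
6 | bis(tert-butyldimethylsilyl) ether of 5 | C[C@@]12O[C@@H]1C[C@H](C(C)=C)[C@@H](O[Si](C)(C)C(C)(C)C)[C@@H]2O[Si](C)(C)C(C)(C)C | intermediate
7 | C5,C10-diol from hydrolysis of epoxide 6 (not isolated) | C[C@]1(O)[C@H](O)C[C@H](C(C)=C)[C@@H](O[Si](C)(C)C(C)(C)C)[C@@H]1O[Si](C)(C)C(C)(C)C | intermediate
8 | (3R,4R,5S)-4,5-bis[(tert-butyldimethylsilyl)oxy]-6-oxo-3-(prop-1-en-2-yl)heptanal | CC(=O)[C@@H](O[Si](C)(C)C(C)(C)C)[C@H](O[Si](C)(C)C(C)(C)C)[C@@H](C(C)=C)CC=O | intermediate
9 | dimethyl acetal of 8, 7,7-dimethoxy-3,4-bis(TBSO)-5-(prop-1-en-2-yl)heptan-2-one | CC(=O)[C@@H](O[Si](C)(C)C(C)(C)C)[C@H](O[Si](C)(C)C(C)(C)C)[C@@H](C(C)=C)CC(OC)OC | intermediate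
10 | 2-(3-chloropropyl)-2-methyl-1,3-dioxolane | CC1(CCCCl)OCCO1 | starting material
11 | [3-(2-methyl-1,3-dioxolan-2-yl)propyl]magnesium chloride (not isolated) | CC1(CCC[Mg]Cl)OCCO1 | intermediate
12 | Felkin adduct of 9 and 11: (10R) tertiary alcohol with C5 dimethyl acetal and C4 dioxolane | C[C@@](O)(CCCC1(C)OCCO1)[C@@H](O[Si](C)(C)C(C)(C)C)[C@H](O[Si](C)(C)C(C)(C)C)[C@@H](C(C)=C)CC(OC)OC | intermediate
13 | seco hydroxy keto-aldehyde: C5 aldehyde, C4 methyl ketone, C10 tertiary alcohol, 8,9-bis-TBS | C[C@@](O)(CCCC(C)=O)[C@@H](O[Si](C)(C)C(C)(C)C)[C@H](O[Si](C)(C)C(C)(C)C)[C@@H](C(C)=C)CC=O | intermediate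
14 | 8,9-bis(TBSO)germacr-11(13)-ene-4,5,10-triol (C4 and C5 mixed) | C[C@@]1(O)CCCC(C)(O)C(O)C[C@H](C(C)=C)[C@@H](O[Si](C)(C)C(C)(C)C)[C@@H]1O[Si](C)(C)C(C)(C)C | intermediate
15 | 8,9-bis(TBSO)-4,10-dihydroxygermacr-11(13)-en-5-one (C4 mixed) | C[C@@]1(O)CCCC(C)(O)C(=O)C[C@H](C(C)=C)[C@@H](O[Si](C)(C)C(C)(C)C)[C@@H]1O[Si](C)(C)C(C)(C)C | intermediate
16 | C4-epimeric mixture of 8,9-bis(TBSO)-10-hydroxygermacr-11(13)-en-5-one (not isolated) | C[C@@]1(O)CCCC(C)C(=O)C[C@H](C(C)=C)[C@@H](O[Si](C)(C)C(C)(C)C)[C@@H]1O[Si](C)(C)C(C)(C)C | intermediate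
17 | (4S,7R,8R,9S,10R)-8,9-bis(TBSO)-10-hydroxygermacr-11(13)-en-5-one | C[C@@]1(O)CCC[C@H](C)C(=O)C[C@H](C(C)=C)[C@@H](O[Si](C)(C)C(C)(C)C)[C@@H]1O[Si](C)(C)C(C)(C)C | intermediate
18 | bridged hemiketal of 17 (5-hydroxy-5,10-epoxide, not isolated) | CC(C)(C)[Si](C)(C)O[C@@H]2[C@@H](C(C)=C)C[C@@]1(O)O[C@](C)(CCC[C@@H]1C)[C@H]2O[Si](C)(C)C(C)(C)C | intermediate
19 | bridgehead oxocarbenium triflate (C5=O+–C10, not isolated) | CC(C)(C)[Si](C)(C)O[C@@H]2[C@@H](C(C)=C)CC1=[O+][C@](C)(CCC[C@@H]1C)[C@H]2O[Si](C)(C)C(C)(C)C.[O-]S(=O)(=O)C(F)(F)F | intermediate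
20 | (4S,5R,7R,8R,9S,10R)-8,9-bis(TBSO)-5,10-epoxygermacr-11(13)-ene | CC(C)(C)[Si](C)(C)O[C@@H]2[C@@H](C(C)=C)C[C@H]1O[C@](C)(CCC[C@@H]1C)[C@H]2O[Si](C)(C)C(C)(C)C | intermediate
21 | 12-hydroxy derivative of 20 (allylic alcohol, not isolated) | CC(C)(C)[Si](C)(C)O[C@@H]2[C@@H](C(CO)=C)C[C@H]1O[C@](C)(CCC[C@@H]1C)[C@H]2O[Si](C)(C)C(C)(C)C | intermediate
22 | 8,9-bis(TBSO)-5,10-epoxygermacr-11(13)-en-12-al | CC(C)(C)[Si](C)(C)O[C@@H]2[C@@H](C(C=O)=C)C[C@H]1O[C@](C)(CCC[C@@H]1C)[C@H]2O[Si](C)(C)C(C)(C)C | intermediate
23 | 8,9-bis(TBSO)-5,10-epoxygermacr-11(13)-en-12-oic acid | CC(C)(C)[Si](C)(C)O[C@@H]2[C@@H](C(C(=O)O)=C)C[C@H]1O[C@](C)(CCC[C@@H]1C)[C@H]2O[Si](C)(C)C(C)(C)C | intermediate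
24 | 8,9-dihydroxy-5,10-epoxygermacr-11(13)-en-12-oic acid (not isolated) | O[C@@H]2[C@@H](C(C(=O)O)=C)C[C@H]1O[C@](C)(CCC[C@@H]1C)[C@H]2O | intermediate
25 | 9-hydroxy-5,10-epoxygermacr-11(13)-en-12,8-olide | C=C1C(=O)O[C@@H]2[C@@H]1C[C@H]1O[C@](C)(CCC[C@@H]1C)[C@H]2O | intermediate
26 | (R)-2-methylbutanoic acid | CC[C@@H](C)C(=O)O | starting material
27 | CNP0136059.1, 9-O-[(R)-2-methylbutanoyl]-5,10-epoxygermacr-11(13)-en-12,8-olide | C=C1C(=O)O[C@@H]2[C@@H]1C[C@H]1O[C@](C)(CCC[C@@H]1C)[C@H]2OC(=O)[C@H](C)CC | target

**Count and risks**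

Total step count: 16. Longest linear sequence: 16 steps, from 1 to 27; 10 and 26 are purchased and enter in steps 7 and 16.

Steps most likely to fail:

1. Step 9, closure of the ten-membered ring. Intermolecular coupling or plain reduction of the two carbonyl groups may outrun formation of the strained medium ring. Fallback, from 9 back to 17: (4-bromopent-4-en-1-yl)magnesium bromide, made from 2,5-dibromopent-1-ene (C=C(Br)CCCBr), is added to keto-acetal 9 under the same Felkin–Anh control to give bromoalkenyl carbinol F1. Acid hydrolysis of the acetal gives hydroxy aldehyde F2. An intramolecular Nozaki–Hiyama–Kishi coupling (CrCl2, NiCl2 cat., DMSO–THF, high dilution) then forms the C4–C5 bond and gives ten-membered allylic alcohol F3. Dess–Martin oxidation gives α-methylene ketone F4, and conjugate reduction with [(Ph3P)CuH]6 followed by DBU rejoins the route at 17.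

2. Step 11, deoxygenation and C4 equilibration. Reductive cleavage of the unactivated tertiary α-hydroxyl may be sluggish, and the base equilibration may settle on the unwanted C4 epimer. Fallback, from 15 back to 17: dehydration of 15 with methyl N-(triethylammoniumsulfonyl)carbamate gives α-methylene ketone F5 (the same structure as F4). Conjugate reduction with [(Ph3P)CuH]6 and t-BuOH at low temperature delivers hydride to C15 and protonates the copper enolate from its open face, so C4 is set under kinetic instead of thermodynamic control. Ketone 17 is taken on without base treatment.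

3. Step 12, the transannular reductive etherification. Ionisation at the bridgehead may be slow, so that proton loss from C4 (epimerisation through the enol ether) or silyl ether cleavage competes with hydride capture. Fallback, from 17 to 20: NaBH4 reduction gives 5,10-diol F6, used as the C5 epimer with its hydroxyl on the face opposite the C10 oxygen; the other epimer is reoxidised to 17. Methanesulfonyl chloride and Et3N esterify only the secondary hydroxyl to give mesylate F7. KN(SiMe3)2 then closes the ether by a transannular Williamson displacement with inversion at C5, which gives 20.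

Further compounds
F1 | step 9 | bromoalkenyl carbinol, (10R) tertiary alcohol with 4-bromopent-4-enyl chain and C5 dimethyl acetal | C[C@@](O)(CCCC(Br)=C)[C@@H](O[Si](C)(C)C(C)(C)C)[C@H](O[Si](C)(C)C(C)(C)C)[C@@H](C(C)=C)CC(OC)OC
F2 | step 9 | hydroxy aldehyde with 2-bromoalkene terminus | C[C@@](O)(CCCC(Br)=C)[C@@H](O[Si](C)(C)C(C)(C)C)[C@H](O[Si](C)(C)C(C)(C)C)[C@@H](C(C)=C)CC=O
F3 | step 9 | ten-membered allylic alcohol, 8,9-bis(TBSO)germacra-4(15),11(13)-diene-5,10-diol | C[C@@]1(O)CCCC(=C)C(O)C[C@H](C(C)=C)[C@@H](O[Si](C)(C)C(C)(C)C)[C@@H]1O[Si](C)(C)C(C)(C)C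
F4 | step 9 | α-methylene ketone, 8,9-bis(TBSO)-10-hydroxygermacra-4(15),11(13)-dien-5-one | C[C@@]1(O)CCCC(=C)C(=O)C[C@H](C(C)=C)[C@@H](O[Si](C)(C)C(C)(C)C)[C@@H]1O[Si](C)(C)C(C)(C)C
F5 | step 11 | α-methylene ketone from dehydration of 15 (same structure as F4) | C[C@@]1(O)CCCC(=C)C(=O)C[C@H](C(C)=C)[C@@H](O[Si](C)(C)C(C)(C)C)[C@@H]1O[Si](C)(C)C(C)(C)C
F6 | step 12 | 8,9-bis(TBSO)germacr-11(13)-ene-5,10-diol, C5 hydroxyl anti to the C10 oxygen | C[C@@]1(O)CCC[C@H](C)[C@@H](O)C[C@H](C(C)=C)[C@@H](O[Si](C)(C)C(C)(C)C)[C@@H]1O[Si](C)(C)C(C)(C)C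
F7 | step 12 | C5 methanesulfonate of F6 | C[C@@]1(O)CCC[C@H](C)[C@@H](OS(C)(=O)=O)C[C@H](C(C)=C)[C@@H](O[Si](C)(C)C(C)(C)C)[C@@H]1O[Si](C)(C)C(C)(C)C
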